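Count target against the solid reagent charged, not against the substrate.

| flask | solid substrate | solid reagent | remark | time |
|---|---|---|---|---|
| blue | 0.020 M | 0.016 M | run made earlier |  |
| grey | 0.020 M | 0.036 M | run made earlier |  |
| green | 0.030 M | 0.024 M | run made earlier |  |
| flask | 0.020 M | 0.0240 M |  | 10 min |

| run | time / min | target / % | dissolved substrate / % | solid substrate / % |
|---|---|---|---|---|
| blue | 1.33 | 1.1 | 6.3 | 93.2 |
| blue | 2.50 | 2.4 | 9.3 | 86.1 |
| blue | 4.00 | 5.6 | 14.4 | 78.1 |
| blue | 5.00 | 4.7 | 15.9 | 73.6 |
| blue | 6.00 | 5.5 | 15.9 | 70.6 |
| grey | 0.500 | 0.4 | 3.3 | 97.8 |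
| grey | 1.50 | 2.1 | 5.6 | 91.9 |
| grey | 3.00 | 6.9 | 9.3 | 83.8 |
| grey | 4.00 | 9.0 | 10.4 | 78.8 |
| grey | 6.00 | 12.9 | 14.6 | 68.7 |
| green | 0.500 | 0 | 2.4 | 97.9 |
| green | 1.50 | 0.8 | 4.1 | 94.6 |
| green | 3.00 | 2.7 | 5.9 | 89.5 |
| green | 4.00 | 5.7 | 8.4 | 86.4 |
| green | 6.00 | 4.8 | 11.1 | 79.4 |

(each reading ± 0.5 percentage points)

- percentages count the solid substrate that a species holds: one side product counts as two
- solid, in amounts per volume of the solution: solid substrate, solid reagent
- steps that have been proposed: solid reagent <-> partner; partner -> decomposed reagent; solid substrate <-> dissolved substrate; 2 dissolved substrate -> side product; dissolved substrate + partner -> target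
- at the start none of the solid reagent is in solution
- at the start none of the solid substrate is in solution
- dissolved substrate means what is dissolved; the solid is not counted in it

- how much target there is at 10 min, in percent of the solid substrate charged
- concentration of dissolved substrate in solution at 10 min, in percent of saturation

Blue target sits flat at 5.6 %, 4.7 % and 5.5 % from 4.00 min on while its solid substrate keeps falling, so I take the reagent side as what ended it. Averaged and converted, that plateau puts 6.58 % of the charged reagent into target: this is the capture share, target made per solid reagent charged. Green, with both charges different, should then level at 5.27 %, and it reads 5.7 % and 4.8 %. So for this flask I commit to 7.90 % target and offer no figure for saturation.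

The forecast says 14 % target and 37 % of saturation, on these grounds: “roughly first order in both reagent and dissolved substrate, with an induction period”.

The flask gives 8.91 % target and 27.1 % of saturation.

    solid reagent ⇌ partner, rate k1*(cs1 - [partner]) while solid is left; crystals form when [partner] > cs1 (solubility = 19.0 mM, k = 0.0270 /s)
    partner → decomposed reagent (k = 0.00950 /s)
    solid substrate ⇌ dissolved substrate, rate k3*(cs3 - [dissolved substrate]) while solid is left; crystals form when [dissolved substrate] > cs3 (solubility = 15.0 mM, k = 0.00130 /s)
    2 dissolved substrate → side product (k = 0.380 /M/s)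
    dissolved substrate + partner → target (k = 0.500 /M/s)

Target stays low in this flask because partner decomposes while the solid substrate dissolves slowly: the flask's 8.91 % becomes 38.9 % without the decomposition and 32.3 % with fast dissolving. This flask is charged with more solid reagent than solid substrate, yet its solid reagent stands at 0 % by 5.00 min and [partner] at 5.62 × 10⁻⁵ M by 10.0 min, and its capture share comes to 7.43 %. Carried to the neighbour flask with 0.080 M of solid substrate, my 6.58 % predicts 1.98 % target, and that flask holds 2.23 %.

(The numbers in the tables come from a simulation on assumed constants; scatter was added.)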